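**Retrosynthetic overview**
1. Target 9 ⇒ open the C10–O lactone bond (photochemical hydro-lactonisation in the forward sense) to the Δ1(10) seco-acid 7, handled as its disodium salt 6.
2. 6 ⇒ iso-GA3 4 by lactone hydrolysis; the C2–O bond is kept.
3. 4 ⇒ gibberellic acid 1 (fermentation product) by allylic lactone 1,3-shift.
4. Rings A to D and C3, C4, C5, C6, C8, C9, C13 are bought in 1. C2 is set in step 1 and C10 is re-set in step 3, both by the carboxyl fixed at C4; the γ-lactone ring is re-formed last.

Assumption: the SMILES decodes to the trans-diaxial 2,3-diol with the 2-OH on the face of the lactone bridge (α) and the 3-OH on the face of the C18 methyl (β), i.e. 2α-hydroxy-GA1 (2-epi-GA8), where GA1 is 1,2-dihydro-GA3. α/β follow the customary gibberellin drawing, and gibberellic acid is taken as commercially available.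

**Step 1**
Reactants: 1 gibberellic acid (GA3)
Product: 4 iso-gibberellic acid (iso-GA3), via potassium gibberellate 2 (not isolated), via potassium iso-gibberellate 3 (not isolated)
Conditions: aq. KOH (0.05 M, 1.5 equiv), Ar, 20 °C, 2–4 h (HPLC, stop when 1 is consumed); then 1 M HCl to pH 3, 0 °C, EtOAc; crystallise
Reagents that add atoms: none
Why: Dilute alkali triggers the known allylic lactone 1,3-transposition of gibberellic acid (net SN2′-type shift of the acyloxy group), in which the C19 carboxylate, held on the α face by C4, leaves C10 and ends up bonded to C2 on the same face as the alkene moves to C1=C10, so the 2α-oxygen is set by C4.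

**Step 2**
Reactants: 4 iso-gibberellic acid (iso-GA3)
Product: 6 disodium 2α,3β,13-trihydroxy-20-norgibberella-1(10),16-diene-7,19-dioate, via sodium iso-gibberellate 5 (not isolated)
Conditions: aq. NaOH (0.5 M, 2.05 equiv), Ar, 20 → 35 °C, 8 h (HPLC); freeze-dry
Reagents that add atoms: sodium hydroxide, [Na+].[OH-]
Why: The first equivalent of NaOH forms salt 5 and the second saponifies the secondary allylic lactone by acyl–oxygen cleavage (BAc2), which leaves the C2–O bond untouched, so the 2α-hydroxyl is released with retention, and keeping the product as the dicarboxylate prevents re-closure to 4.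

**Step 3**
Reactants: 6 disodium 2α,3β,13-trihydroxy-20-norgibberella-1(10),16-diene-7,19-dioate
Product: 9 2α-hydroxy-GA1 (CNP0265952.2), via monosodium seco-acid 7 (not isolated), via target sodium carboxylate 8 (not isolated)
Conditions: 1 M HCl to pH 4.8 (about 1 equiv); p-xylene (50 mM), t-BuOH/H2O 3:1 (5 mM in substrate), Ar, hν 254 nm (low-pressure mercury lamp, quartz), 15 °C; then 1 M HCl to pH 3, 0 °C, EtOAc
Reagents that add atoms: none
Why: Proposed new method: an intramolecular, carboxylic-acid-relayed photoprotonation–lactonisation that isomerises 7 to 8 – energy transfer from excited p-xylene twists the ring A cyclohexene C1=C10 into its strained trans-like form, the axial 19-CO2H protonates it at C1, and the tertiary C10 cation/19-carboxylate pair collapses to the γ-lactone, which can only close on the α face because C4 holds the carboxyl there (natural C10 configuration), while the exocyclic C16=C17 relaxes without strain and is not protonated; the closest known reaction type is the Kropp–Marshall arene-sensitised photoprotonation of cyclohexenes and octalins with intermolecular Markovnikov addition of alcohols, water or acetic acid, which to my knowledge has not been shown with an internal carboxyl group on a polyfunctional substrate of this kind.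

**Compound list**
1 | gibberellic acid (GA3, CAS 77-06-5): 3β,13-dihydroxy-20-norgibberella-1,16-diene-7,19-dioic acid 19,10-lactone; lactone bridge α, 3-OH and C18 methyl β | C=C1C[C@]23C[C@@]1(O)CC[C@H]2[C@@]12C=C[C@H](O)[C@@](C)(C(=O)O1)[C@H]2[C@@H]3C(=O)O | starting material
2 | potassium gibberellate: potassium 7-carboxylate of 1 (not isolated) | C=C1C[C@]23C[C@@]1(O)CC[C@H]2[C@@]12C=C[C@H](O)[C@@](C)(C(=O)O1)[C@H]2[C@@H]3C(=O)[O-].[K+] | intermediate
3 | potassium iso-gibberellate: potassium 7-carboxylate of 4 (not isolated) | C=C1C[C@]23C[C@@]1(O)CC[C@H]2C1=C[C@@H]4[C@H](O)[C@@](C)(C(=O)O4)[C@H]1[C@@H]3C(=O)[O-].[K+] | intermediate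
4 | iso-gibberellic acid (iso-GA3): 3β,13-dihydroxy-20-norgibberella-1(10),16-diene-7,19-dioic acid 19,2α-lactone; all other centres as in 1 | C=C1C[C@]23C[C@@]1(O)CC[C@H]2C1=C[C@@H]4[C@H](O)[C@@](C)(C(=O)O4)[C@H]1[C@@H]3C(=O)O | intermediate
5 | sodium iso-gibberellate: sodium 7-carboxylate of 4 (not isolated) | C=C1C[C@]23C[C@@]1(O)CC[C@H]2C1=C[C@@H]4[C@H](O)[C@@](C)(C(=O)O4)[C@H]1[C@@H]3C(=O)[O-].[Na+] | intermediate
6 | disodium 2α,3β,13-trihydroxy-20-norgibberella-1(10),16-diene-7,19-dioate (ring-opened iso-GA3; trans 2α,3β-diol, both carboxylates as sodium salts) | C=C1C[C@]23C[C@@]1(O)CC[C@H]2C1=C[C@@H](O)[C@H](O)[C@@](C)(C(=O)[O-])[C@H]1[C@@H]3C(=O)[O-].[Na+].[Na+] | intermediate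
7 | monosodium seco-acid: monosodium salt of the diacid of 6, drawn as the 19-CO2H/7-carboxylate form (not isolated) | C=C1C[C@]23C[C@@]1(O)CC[C@H]2C1=C[C@@H](O)[C@H](O)[C@@](C)(C(=O)O)[C@H]1[C@@H]3C(=O)[O-].[Na+] | intermediate
8 | target sodium carboxylate: sodium 7-carboxylate of 9 (not isolated) | C=C1C[C@]23C[C@@]1(O)CC[C@H]2[C@@]12C[C@@H](O)[C@H](O)[C@@](C)(C(=O)O1)[C@H]2[C@@H]3C(=O)[O-].[Na+] | intermediate
9 | 2α-hydroxy-GA1 (2-epi-GA8, CNP0265952.2): 2α,3β,13-trihydroxy-20-norgibberell-16-ene-7,19-dioic acid 19,10-lactone; trans-diaxial 2,3-diol, lactone bridge α | C=C1C[C@]23C[C@@]1(O)CC[C@H]2[C@@]12C[C@@H](O)[C@H](O)[C@@](C)(C(=O)O1)[C@H]2[C@@H]3C(=O)O | target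

**Totals**
Total step count: 3. Longest linear sequence: 3. Crystalline 4 is isolated as the one purification point, because the salts that follow cannot be purified without risk of re-lactonisation.

**Steps most likely to fail**

Step 3 (proposed new step, highest risk). The fused ring A alkene may twist inefficiently. The C10 cation may lose a proton to alkene isomers, be trapped by water, or be captured on the β face by the 7-carboxylate. The seco-acid may also re-close thermally to 4; recovered 4 can be recycled through step 2. Fallback with known chemistry, setting out from 6 and rejoining at 9: iodolactonisation of 6 (I2 1.0 equiv, NaHCO3 buffer, THF/H2O, 0 °C, dark) closes the 19,10-lactone by anti addition to give sodium 1β-iodo-2α,3β,13-trihydroxy-20-norgibberell-16-ene-7,19-dioate 19,10-lactone F1. Acidification (1 M HCl, pH 3, 0 °C) gives the free 1β-iodo lactone acid F2. Radical deiodination (Bu3SnH 1.3 equiv, AIBN cat., THF/toluene, 75 °C) then delivers 9.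

Step 2. Hydroxide may cause retro-aldol epimerisation at C3 before the lactone opens, or the hydrolysis may stall. Fallback, setting out from 4 and rejoining at 6: enzymatic hydrolysis with pig liver esterase in water at pH 7.5 and 25 °C, held by pH-stat titration with 0.1 M NaOH (2 equiv consumed), then freeze-drying. It passes through 5 and avoids strongly basic medium; new compounds: none F0.

Step 1. The isomerisation may be accompanied by diene acids (gibberellenic-type elimination products) or by early hydrolysis of the new lactone. Fallback, setting out from 1 and rejoining at 4: a transition-metal allylic transposition on free acid 1 with Pd(PPh3)4 (5 mol %, zerovalent palladium) in THF at 20 °C, with no hydroxide present. Ionisation of the allylic lactone occurs anti to the leaving carboxylate, and the tethered carboxylate returns anti to palladium at the less hindered C2, giving the same 19,2α-lactone by net suprafacial shift; new compounds: none F0.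

**Further compounds**
F1 | step 3 | sodium 1β-iodo-2α,3β,13-trihydroxy-20-norgibberell-16-ene-7,19-dioate 19,10-lactone | C=C1C[C@]23C[C@@]1(O)CC[C@H]2[C@@]12[C@H](I)[C@@H](O)[C@H](O)[C@@](C)(C(=O)O1)[C@H]2[C@@H]3C(=O)[O-].[Na+]
F2 | step 3 | 1β-iodo-2α,3β,13-trihydroxy-20-norgibberell-16-ene-7,19-dioic acid 19,10-lactone | C=C1C[C@]23C[C@@]1(O)CC[C@H]2[C@@]12[C@H](I)[C@@H](O)[C@H](O)[C@@](C)(C(=O)O1)[C@H]2[C@@H]3C(=O)O
F0 | step 2 | none | none
F0 | step 1 | none | none
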